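**Assumption:** The HyperBTM enantiomer that gives the drawn absolute sense in step 3 is chosen by trial (both are commercial); bicyclic compounds carry clerodane numbering (C1–C10 decalin, C11 on C9, C17/C18/C19/C20 methyls on C8/C4/C5/C9) and β is the face of the C19 methyl.

**Retrosynthetic overview**
- The butenolide ring is bought intact (tetronic acid, used as its triflate) and joined last by a Heck reaction to a C9 vinyl group; the C18 methyl comes from Negishi coupling of a ring-A vinyl triflate.
- Ring-B oxygens: the 7α,8α-diol from OsO4 on a Δ7 alkene anti to a 6β-acetate; the 6β-OH from hydride reduction of a C6 enone.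
- Key disconnection: rings A and B are made together (bonds C5–C10 and C8–C9) by an isothiourea-catalysed double Michael cycloisomerisation of an acyclic ynone/1,3-diketone/aryl enoate, which sets C5, C9 and C10.
- The acyclic precursor comes from C-acylation of hex-4-yn-3-one with hex-5-enoyl chloride, then cross-metathesis with pentafluorophenyl methacrylate.
- Ring order: ring A, then ring B in the same flask (step 3); the lactone ring is never built.

**Step 1**
Reactants: 1 hex-4-yn-3-one; 2 hex-5-enoyl chloride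
Product: 3 7-methylundec-1-en-9-yne-6,8-dione
Conditions: LiN(SiMe3)2 (2.1 equiv), THF, −78 °C; then 2, −78 → 0 °C; aq. NH4Cl, no acid (acid would close the γ-pyrone)
Reagents that add atoms: none
Why: Crossed Claisen C-acylation of a ketone enolate; 1 can enolise only on its ethyl side and the second equivalent of base deprotonates the product diketone, which drives C-acylation (the new CH(Me) centre is labile and irrelevant).

**Step 2**
Reactants: 3 7-methylundec-1-en-9-yne-6,8-dione; 4 pentafluorophenyl methacrylate (5 equiv)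
Product: 5 pentafluorophenyl (2E)-2,8-dimethyl-7,9-dioxododec-2-en-10-ynoate
Conditions: second-generation Hoveyda–Grubbs catalyst (5 mol %), CH2Cl2, 40 °C
Reagents that add atoms: none
Why: Olefin cross-metathesis of a terminal alkene with excess methacrylate ester gives the trisubstituted (E)-enoate under thermodynamic control; the internal electron-poor alkyne is a poor metathesis partner.

**Step 3**
Reactants: 5 pentafluorophenyl (2E)-2,8-dimethyl-7,9-dioxododec-2-en-10-ynoate
Product: 7 pentafluorophenyl (1R,4aR,8aS)-1,2,4a-trimethyl-4,5-dioxo-1,4,4a,5,6,7,8,8a-octahydronaphthalene-1-carboxylate, via monocyclic acylammonium enolate 6 (not isolated)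
Conditions: HyperBTM (15 mol %, as the single enantiomer that gives the drawn configuration), LiCl (1.0 equiv), i-Pr2NEt (1.5 equiv), MeCN (0.02 M), 0 °C → rt
Reagents that add atoms: none
Why: Proposed new method: the isothiourea is acylated by the aryl ester to give an α,β-unsaturated acyl ammonium ion; the lithium-chelated diketonate carbon C5 attacks its β-carbon C10 6-exo on the face left open by the catalyst (sets C10 and the absolute configuration; the U-shaped chelate in a chair transition state places the ynoyl group equatorial and the C19 methyl axial, trans to H10); the fully substituted ammonium enolate 6 then adds 6-endo-dig to the chelation-activated ynone with H10 eclipsing the enolate (A(1,3) strain), so C9 closes with the C20 methyl axial and the carboxyl group equatorial, and pentafluorophenoxide rebound frees the catalyst; closest known reaction types are isothiourea-catalysed Michael additions to α,β-unsaturated acyl ammonium ions with aryloxide turnover, acyl-ammonium Michael–aldol–lactonisation cascades and ammonium-enolate additions to ynones (intramolecular double Michael reaction).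

**Step 4**
Reactants: 7 pentafluorophenyl (1R,4aR,8aS)-1,2,4a-trimethyl-4,5-dioxo-1,4,4a,5,6,7,8,8a-octahydronaphthalene-1-carboxylate
Product: 8 ring-A vinyl triflate (4-triflyloxy-Δ3; 6-oxo-Δ7; 9α-CO2C6F5)
Conditions: KN(SiMe3)2 (1.05 equiv), THF, −78 °C; then Comins reagent, −78 °C
Reagents that add atoms: Comins reagent, N-(5-chloropyridin-2-yl)bis(trifluoromethanesulfonimide), O=S(=O)(N(c1ccc(Cl)cn1)S(=O)(=O)C(F)(F)F)C(F)(F)F
Why: Kinetic enolate O-triflation: the C4 ketone has α-hydrogens only at C3, the enone offers only its slower γ-methyl and the ester has no α-hydrogen, so one enol triflate forms and no stereocentre is touched.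

**Step 5**
Reactants: 8 ring-A vinyl triflate (4-triflyloxy-Δ3; 6-oxo-Δ7; 9α-CO2C6F5)
Product: 9 6β,11-diol (6β-hydroxy-Δ7; 9α-CH2OH; 4-triflyloxy-Δ3)
Conditions: i-Bu2AlH (6 equiv), CH2Cl2, −78 → −20 °C; aq. potassium sodium tartrate
Reagents that add atoms: none
Why: Hydride reduction (1,2-reduction of the enone and reduction of the activated ester to the primary alcohol); hydride enters C6 from the α face, opposite the adjacent axial C19 methyl, giving the 6β (equatorial) alcohol.

**Step 6**
Reactants: 9 6β,11-diol (6β-hydroxy-Δ7; 9α-CH2OH; 4-triflyloxy-Δ3)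
Product: 10 6β-hydroxy-11-aldehyde
Conditions: TEMPO (10 mol %), PhI(OAc)2 (1.2 equiv), CH2Cl2, rt
Reagents that add atoms: none
Why: Oxoammonium (TEMPO) oxidation is selective for the primary alcohol over the secondary allylic alcohol that is flanked by a quaternary carbon.

**Step 7**
Reactants: 10 6β-hydroxy-11-aldehyde
Product: 11 6β-acetoxy-11-aldehyde
Conditions: Ac2O (3 equiv), pyridine, DMAP (0.1 equiv), CH2Cl2, rt
Reagents that add atoms: acetic anhydride, CC(=O)OC(C)=O
Why: DMAP-catalysed acylation of the only hydroxyl group, with retention at C6; the aldehyde has no α-hydrogen.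

**Step 8**
Reactants: 11 6β-acetoxy-11-aldehyde
Product: 12 6β-acetoxy-7α,8α-dihydroxy-11-aldehyde (8β-Me)
Conditions: OsO4 (5 mol %), NMO (2 equiv), acetone/H2O 4:1, rt
Reagents that add atoms: osmium tetroxide, O=[Os](=O)(=O)=O; N-methylmorpholine N-oxide, C[N+]1([O-])CCOCC1; water, O
Why: Upjohn syn-dihydroxylation: Δ7 is the only nucleophilic alkene (the enol triflate is inert) and OsO4 adds from the α face, anti to the allylic acetate (Kishi model) and away from the two axial β-methyls, setting 7α-OH and 8α-OH.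

**Step 9**
Reactants: 12 6β-acetoxy-7α,8α-dihydroxy-11-aldehyde (8β-Me)
Product: 13 6β-acetoxy-8α-hydroxy-7α-isobutyryloxy-11-aldehyde
Conditions: (i-PrCO)2O (2 equiv), Et3N (3 equiv), DMAP (0.2 equiv), CH2Cl2, 0 °C → rt
Reagents that add atoms: isobutyric anhydride, CC(C)C(=O)OC(=O)C(C)C
Why: DMAP-catalysed acylation takes the secondary 7-OH and leaves the tertiary 8-OH free.

**Step 10**
Reactants: 13 6β-acetoxy-8α-hydroxy-7α-isobutyryloxy-11-aldehyde
Product: 14 9α-vinyl compound (ring-A vinyl triflate retained)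
Conditions: Zn, CH2Br2, TiCl4 (preformed Takai–Lombardo reagent), THF/CH2Cl2, 0 °C → rt
Reagents that add atoms: dibromomethane, BrCBr
Why: Takai–Lombardo methylenation is non-basic and selective for the aldehyde over esters, so the β-hydroxy aldehyde is never exposed to retro-aldol conditions.

**Step 11**
Reactants: 14 9α-vinyl compound (ring-A vinyl triflate retained)
Product: 15 6β-acetoxy-8α-hydroxy-7α-isobutyryloxy-13,14,15,16-tetranorcleroda-3,11-diene
Conditions: Pd(PPh3)4 (5 mol %), MeZnCl (4 equiv), THF, 0 → 45 °C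
Reagents that add atoms: methylzinc chloride, C[Zn]Cl
Why: Negishi coupling of the enol triflate installs the C18 methyl and the Δ3 alkene; the esters tolerate the organozinc and the tertiary alcohol only consumes one equivalent.

**Step 12**
Reactants: 16 tetronic acid
Product: 17 5-oxo-2,5-dihydrofuran-3-yl trifluoromethanesulfonate
Conditions: Tf2O (1.1 equiv), i-Pr2NEt (1.2 equiv), CH2Cl2, −78 °C
Reagents that add atoms: trifluoromethanesulfonic anhydride, O=S(=O)(OS(=O)(=O)C(F)(F)F)C(F)(F)F
Why: O-sulfonylation of the enol of a vinylogous acid gives the vinylogous acyl triflate.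

**Step 13**
Reactants: 15 6β-acetoxy-8α-hydroxy-7α-isobutyryloxy-13,14,15,16-tetranorcleroda-3,11-diene; 17 5-oxo-2,5-dihydrofuran-3-yl trifluoromethanesulfonate
Product: 18 (5R,6R,7S,8R,9R,10S)-6-acetoxy-8-hydroxy-7-isobutyryloxycleroda-3,11E,13-trien-15,16-olide (CNP0207114.1)
Conditions: Pd(OAc)2 (10 mol %), P(o-tol)3 (20 mol %), Et3N (3 equiv), n-Bu4NCl (1 equiv), DMF, 70 °C
Reagents that add atoms: none
Why: Mizoroki–Heck reaction: zerovalent palladium inserts into the triflate, the butenolide carbon adds to the terminal carbon of the neopentyl vinyl group, and β-hydride elimination can only occur from C12 (C9 is quaternary), giving the (E)-11,12-alkene.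

**Compound list**
1 | hex-4-yn-3-one | CCC(=O)C#CC | starting material
2 | hex-5-enoyl chloride | C=CCCCC(=O)Cl | starting material
3 | 7-methylundec-1-en-9-yne-6,8-dione (racemic, labile centre) | C=CCCCC(=O)C(C)C(=O)C#CC | intermediate
4 | pentafluorophenyl methacrylate | CC(=C)C(=O)Oc1c(F)c(F)c(F)c(F)c1F | starting material
5 | pentafluorophenyl (2E)-2,8-dimethyl-7,9-dioxododec-2-en-10-ynoate (racemic, labile centre) | CC#CC(=O)C(C)C(=O)CCC/C=C(\C)C(=O)Oc1c(F)c(F)c(F)c(F)c1F | intermediate
6 | monocyclic acylammonium enolate (ring A closed, 5β-Me and 10α-H set, HyperBTM bound at C11 and drawn without its configuration) | CC#CC(=O)[C@@]1(C)C(=O)CCC[C@@H]1C(C)=C([O-])[N+]1=C2Sc3ccccc3N2CC(C(C)C)C1c1ccccc1 | intermediate (not isolated)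
7 | pentafluorophenyl (1R,4aR,8aS)-1,2,4a-trimethyl-4,5-dioxo-1,4,4a,5,6,7,8,8a-octahydronaphthalene-1-carboxylate (clerodane numbering: 4,6-dioxo-Δ7, 5β-Me, 9β-Me, 9α-ester, 10α-H) | O=C1C=C(C)[C@](C)(C(=O)Oc3c(F)c(F)c(F)c(F)c3F)[C@H]2CCCC(=O)[C@]12C | intermediate
8 | ring-A vinyl triflate of 7 (4-triflyloxy-Δ3, 6-oxo-Δ7, 9α-CO2C6F5) | O=C1C=C(C)[C@](C)(C(=O)Oc3c(F)c(F)c(F)c(F)c3F)[C@H]2CCC=C(OS(=O)(=O)C(F)(F)F)[C@]12C | intermediate
9 | 6β,11-diol (6β-hydroxy-Δ7, 9α-CH2OH, 4-triflyloxy-Δ3) | O[C@H]1C=C(C)[C@](C)(CO)[C@H]2CCC=C(OS(=O)(=O)C(F)(F)F)[C@]12C | intermediate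
10 | 6β-hydroxy-11-aldehyde (Δ7, 4-triflyloxy-Δ3) | O[C@H]1C=C(C)[C@](C)(C=O)[C@H]2CCC=C(OS(=O)(=O)C(F)(F)F)[C@]12C | intermediate
11 | 6β-acetoxy-11-aldehyde (Δ7, 4-triflyloxy-Δ3) | CC(=O)O[C@H]1C=C(C)[C@](C)(C=O)[C@H]2CCC=C(OS(=O)(=O)C(F)(F)F)[C@]12C | intermediate
12 | 6β-acetoxy-7α,8α-dihydroxy-11-aldehyde (8β-Me, 4-triflyloxy-Δ3) | CC(=O)O[C@H]1[C@H](O)[C@](C)(O)[C@](C)(C=O)[C@H]2CCC=C(OS(=O)(=O)C(F)(F)F)[C@]12C | intermediate
13 | 6β-acetoxy-8α-hydroxy-7α-isobutyryloxy-11-aldehyde (4-triflyloxy-Δ3) | CC(=O)O[C@H]1[C@H](OC(=O)C(C)C)[C@](C)(O)[C@](C)(C=O)[C@H]2CCC=C(OS(=O)(=O)C(F)(F)F)[C@]12C | intermediate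
14 | 9α-vinyl compound (6β-OAc, 7α-O-isobutyryl, 8α-OH, 4-triflyloxy-Δ3) | CC(=O)O[C@H]1[C@H](OC(=O)C(C)C)[C@](C)(O)[C@](C)(C=C)[C@H]2CCC=C(OS(=O)(=O)C(F)(F)F)[C@]12C | intermediate
15 | 6β-acetoxy-8α-hydroxy-7α-isobutyryloxy-13,14,15,16-tetranorcleroda-3,11-diene | CC(=O)O[C@H]1[C@H](OC(=O)C(C)C)[C@](C)(O)[C@](C)(C=C)[C@H]2CCC=C(C)[C@]12C | intermediate
16 | tetronic acid (4-hydroxyfuran-2(5H)-one) | OC1=CC(=O)OC1 | starting material
17 | 5-oxo-2,5-dihydrofuran-3-yl trifluoromethanesulfonate | O=C1OCC(OS(=O)(=O)C(F)(F)F)=C1 | intermediate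
18 | (5R,6R,7S,8R,9R,10S)-6-acetoxy-8-hydroxy-7-isobutyryloxycleroda-3,11E,13-trien-15,16-olide | CC(=O)O[C@H]1[C@H](OC(=O)C(C)C)[C@](C)(O)[C@](C)(/C=C/C2=CC(=O)OC2)[C@H]2CCC=C(C)[C@]12C | target

**Totals:** 13 steps; longest linear sequence 12 (steps 1–11 and 13).

**Three steps most likely to fail**

Step 3 (acyl transfer from the α-branched aryl ester may be slow; ring-fusion, C9 and enantio-selectivity are predicted, not demonstrated). The fallback sets out from 3 and changes the activation mode. Cross-metathesis of 3 with methacrolein gives (2E)-2,8-dimethyl-7,9-dioxododec-2-en-10-ynal F1. F1 is cyclised under oxidative N-heterocyclic-carbene catalysis (aminoindanol-derived N-mesityl triazolium chloride, DBU 20 mol %, LiCl, 3,3′,5,5′-tetra-tert-butyldiphenoquinone, MeOH added slowly, THF) through the unsaturated acyl azolium and its azolium enolate to the bicyclic methyl ester F2. Comins triflation as in step 4 gives the methyl ester vinyl triflate F3, and i-Bu2AlH reduction of F3 comes back to the route at 9.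

Step 8 (OsO4 may be sluggish on the hindered, acetate-deactivated alkene, and the acetate may migrate to O7). The fallback sets out from 10 and changes the order of oxygenation. The more electron-rich free allylic alcohol 10 is dihydroxylated first (OsO4, NMO, same α face) to the 6β,7α,8α-triol aldehyde F4. The cis-7,8-diol is tied up with 2,2-dimethoxypropane and PPTS as the 7,8-acetonide F5, O6 is acetylated (Ac2O, DMAP) to the acetonide acetate F6, and aqueous acetic acid removes the acetonide to come back at 12.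

Step 13 (Heck insertion into a vinyl group on a quaternary carbon may fail or give regioisomers). The fallback sets out from 13 and reverses the coupling polarity. Takai–Utimoto boryl-olefination of aldehyde 13 (CrCl2, LiI, Cl2CHBpin, THF) gives the (E)-alkenyl pinacolboronate F7. Suzuki–Miyaura coupling of F7 with triflate 17 (PdCl2(dppf), CsF, THF; the electron-poor triflate 17 reacts before the hindered ring-A triflate) gives the dienyl butenolide vinyl triflate F8. Negishi methylation of F8 as in step 11 comes back at the target 18.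

**Further compounds**
F1 | step 3 | (2E)-2,8-dimethyl-7,9-dioxododec-2-en-10-ynal | O=C/C(C)=C/CCCC(=O)C(C)C(=O)C#CC
F2 | step 3 | methyl (1R,4aR,8aS)-1,2,4a-trimethyl-4,5-dioxo-1,4,4a,5,6,7,8,8a-octahydronaphthalene-1-carboxylate | O=C1C=C(C)[C@](C)(C(=O)OC)[C@H]2CCCC(=O)[C@]12C
F3 | step 3 | ring-A vinyl triflate of F2 (4-triflyloxy-Δ3, 6-oxo-Δ7, 9α-CO2Me) | O=C1C=C(C)[C@](C)(C(=O)OC)[C@H]2CCC=C(OS(=O)(=O)C(F)(F)F)[C@]12C
F4 | step 8 | 6β,7α,8α-trihydroxy-11-aldehyde (4-triflyloxy-Δ3) | O[C@H]1[C@H](O)[C@](C)(O)[C@](C)(C=O)[C@H]2CCC=C(OS(=O)(=O)C(F)(F)F)[C@]12C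
F5 | step 8 | 7α,8α-O-isopropylidene-6β-hydroxy-11-aldehyde | O[C@H]1[C@@H]2OC(C)(C)O[C@]2(C)[C@](C)(C=O)[C@H]3CCC=C(OS(=O)(=O)C(F)(F)F)[C@]13C
F6 | step 8 | 6β-acetoxy-7α,8α-O-isopropylidene-11-aldehyde | CC(=O)O[C@H]1[C@@H]2OC(C)(C)O[C@]2(C)[C@](C)(C=O)[C@H]3CCC=C(OS(=O)(=O)C(F)(F)F)[C@]13C
F7 | step 13 | (E)-alkenyl pinacolboronate from 13 (C11=C12–Bpin, ring-A triflate retained) | CC(=O)O[C@H]1[C@H](OC(=O)C(C)C)[C@](C)(O)[C@](C)(/C=C/B2OC(C)(C)C(C)(C)O2)[C@H]2CCC=C(OS(=O)(=O)C(F)(F)F)[C@]12C
F8 | step 13 | 4-triflyloxy-18-nor analogue of the target (dienyl butenolide, ring-A vinyl triflate) | CC(=O)O[C@H]1[C@H](OC(=O)C(C)C)[C@](C)(O)[C@](C)(/C=C/C2=CC(=O)OC2)[C@H]2CCC=C(OS(=O)(=O)C(F)(F)F)[C@]12C
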